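**Retrosynthetic overview**

1. Numbering used below: C3 is the carboxyl carbon and C1–C2 the chain on C10; ring B is C5(=C4Me2)–C6–C7–C8–C9–C10; ring C is C8–C9–C11–C12–C13–C14 (Me on C9, C13 and C14; CH2Ar on C14); α is the face of C8–H, β the face of C9–Me.
2. Enabling feature: in ring B the exocyclic alkene at C5 and the side chain at C10 are the retron of a C5=C10 enol ether, and the bonds C6–C7 and C8–C9 flank the C7–C8 edge. Ring B is therefore the Diels–Alder adduct of a C6=C5(OSi)–C10=C9 diene and a C7=C8 dienophile; since C8 and C9 are also linked through C11–C14, one intramolecular cycloaddition closes rings B and C together and sets C8 and C9 (C10 follows by protonation).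
3. After the key step: formyl removal, then C5 ketone → isopropenyl carbinol δ-lactone → reductive allylic transposition (isopropylidene and free acid in one step) → release of the hydroquinone.
4. Before it: the triene is joined at C9–C11 by B-alkyl Suzuki coupling of an E-enol triflate (from methyl 4-acetyl-5-oxohexanoate) with a 1-alkene. The C13/C14 pair comes from an isomerisation–Claisen sequence with chirality transfer from (R)-but-3-yn-2-ol; the arene enters by Negishi coupling.
5. Ring order: arene (purchased) → rings B and C together (step 16) → temporary δ-lactone ring (step 18, opened in step 19).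

Key step: step 16

Remarks: compound 7 is taken as commercial (otherwise one step from pentane-2,4-dione and methyl acrylate). The triflation of 7 is assumed to show the E-selectivity known for 2-substituted β-keto esters under the same conditions.

**Route**

Step 1
Reactants: 1 (R)-but-3-yn-2-ol
Product: 3 (R)-pent-3-yn-2-ol, via dilithium alkoxide acetylide 2 (not isolated)
Conditions: n-BuLi (2.05 equiv), THF, −78 °C; MeI (1.0 equiv), DMPU, −78 → 0 °C
Reagents that add atoms: iodomethane, CI
Why: C-alkylation of the acetylide terminus of a propargylic alcohol dianion, which is far more nucleophilic than the lithium alkoxide; the carbinol stereocentre is not touched.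

Step 2
Reactants: 3 (R)-pent-3-yn-2-ol
Product: 5 (2R,3Z)-4-iodopent-3-en-2-ol, via cyclic alkenylalanate 4 (not isolated)
Conditions: NaAlH2(OCH2CH2OCH3)2, THF, 0 → 25 °C; then I2, −78 °C
Reagents that add atoms: iodine, II
Why: Hydroxyl-directed trans-hydroalumination of a propargylic alcohol puts aluminium on the remote alkyne carbon, cis to the carbinol carbon, and iodinolysis with retention should give the Z-iodoalkene.

Step 3
Reactants: 5 (2R,3Z)-4-iodopent-3-en-2-ol
Product: 6 (2R,3Z)-4-iodo-2-(prop-2-en-1-yloxy)pent-3-ene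
Conditions: NaH, allyl bromide, THF, 0 °C
Reagents that add atoms: allyl bromide, C=CCBr
Why: Williamson etherification of the sodium alkoxide at low temperature, where the alkenyl iodide and the stereocentre are not involved.

Step 4
Reactants: 7 methyl 4-acetyl-5-oxohexanoate
Product: 8 methyl (4E)-4-acetyl-5-{[(trifluoromethyl)sulfonyl]oxy}hex-4-enoate
Conditions: Tf2O, aq. Me4NOH, toluene, 0 °C
Reagents that add atoms: trifluoromethanesulfonic anhydride, O=S(=O)(OS(=O)(=O)C(F)(F)F)C(F)(F)F
Why: O-sulfonylation of the 1,3-dicarbonyl enolate with a non-chelating ammonium counter-ion, which favours the open enolate with the oxygen anti to the second carbonyl and so the E-enol triflate (stereodivergent enol triflate formation).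

Step 5
Reactants: 9 4-methoxy-2-methylphenol
Product: 10 2-hydroxy-5-methoxy-3-methylbenzaldehyde
Conditions: (CH2O)n, MgCl2, Et3N, MeCN, 80 °C
Reagents that add atoms: paraformaldehyde (formaldehyde unit), C=O
Why: Magnesium phenoxide-directed ortho-formylation (Casnati–Skattebøl type) at the only free ortho position, a second formaldehyde acting as hydride acceptor.

Step 6
Reactants: 10 2-hydroxy-5-methoxy-3-methylbenzaldehyde
Product: 11 2,5-dimethoxy-3-methylbenzaldehyde
Conditions: MeI, K2CO3, DMF, 25 °C
Reagents that add atoms: iodomethane, CI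
Why: Williamson O-methylation of the phenoxide.

Step 7
Reactants: 11 2,5-dimethoxy-3-methylbenzaldehyde
Product: 12 (2,5-dimethoxy-3-methylphenyl)methanol
Conditions: NaBH4, MeOH, 0 °C
Reagents that add atoms: none
Why: Borohydride reduction of the aryl aldehyde.

Step 8
Reactants: 12 (2,5-dimethoxy-3-methylphenyl)methanol
Product: 13 1-(chloromethyl)-2,5-dimethoxy-3-methylbenzene
Conditions: SOCl2, CH2Cl2, 0 °C
Reagents that add atoms: thionyl chloride, O=S(Cl)Cl
Why: Chlorination through the chlorosulfite; the chloride is chosen over the bromide because it inserts zinc without Wurtz homocoupling.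

Step 9
Reactants: 13 1-(chloromethyl)-2,5-dimethoxy-3-methylbenzene; 6 (2R,3Z)-4-iodo-2-(prop-2-en-1-yloxy)pent-3-ene
Product: 15 1-[(2Z,4R)-2-methyl-4-(prop-2-en-1-yloxy)pent-2-en-1-yl]-2,5-dimethoxy-3-methylbenzene, via benzylzinc chloride 14 (not isolated)
Conditions: Zn dust, LiCl, THF, 25 °C; then 6, Pd(OAc)2 (2 mol %), SPhos (4 mol %), THF, 25 °C
Reagents that add atoms: none
Why: LiCl-promoted zinc insertion and Negishi sp3–sp2 coupling, which keeps the alkene geometry, so the benzyl group ends cis to the carbinol carbon; the allyl alkyl ether is not ionised by zerovalent palladium.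

Step 10
Reactants: 15 diallyl ether
Product: 17 (2R,3R,4E)-3-[(2,5-dimethoxy-3-methylphenyl)methyl]-2,3-dimethylhex-4-enal, via E-propenyl ether 16 (not isolated)
Conditions: [IrCl(C8H14)2]2 (1 mol %), PCy3 (6 mol %), NaBPh4 (2 mol %), CH2Cl2/acetone, 23 °C; then PPh3 (6 mol %), ClCH2CH2Cl, 80–100 °C
Reagents that add atoms: none
Why: Iridium-hydride isomerisation of the unhindered O-allyl group to the E-propenyl ether and Claisen rearrangement (isomerisation–Claisen sequence) through a chair in which the carbinol methyl and the propenyl methyl are equatorial and the benzyl group (Z-position) is axial, so the R-carbinol chirality is transferred to C13 and C14 and the old carbinol carbon ends in an E-propenyl group.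

Step 11
Reactants: 17 aldehyde
Product: 18 (3S,4R,5E)-4-[(2,5-dimethoxy-3-methylphenyl)methyl]-3,4-dimethylhepta-1,5-diene
Conditions: Ph3PCH3Br, KN(SiMe3)2, THF, −78 → 0 °C
Reagents that add atoms: methyltriphenylphosphonium bromide, C[P+](c1ccccc1)(c1ccccc1)c1ccccc1.[Br-]
Why: Wittig methylenation supplies C11; at low temperature the non-stabilised ylide should add faster than it enolises the α-branched aldehyde, so C13 is kept.

Step 12
Reactants: 18 diene; 8 enol triflate
Product: 20 methyl (4E,8S,9S,10E)-4-acetyl-9-[(2,5-dimethoxy-3-methylphenyl)methyl]-5,8,9-trimethyldodeca-4,10-dienoate, via B-alkyl-9-BBN 19 (not isolated)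
Conditions: 9-BBN, THF, 0 → 25 °C; then 8, Pd(dppf)Cl2 (5 mol %), AsPh3, aq. K3PO4, DMF, 25 °C
Reagents that add atoms: none
Why: 9-BBN adds anti-Markovnikov only to the monosubstituted alkene (the propenyl group next to the quaternary carbon is too hindered), and B-alkyl Suzuki–Miyaura coupling with the vinylogous acyl triflate forms C9–C11 with retention, so the tether ends trans to the acetyl group.

Step 13
Reactants: 20 enone ester
Product: 22 methyl (4E,8S,9S)-4-acetyl-9-[(2,5-dimethoxy-3-methylphenyl)methyl]-5,8,9-trimethyl-10-oxodec-4-enoate, via vicinal diol 21 (not isolated)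
Conditions: OsO4 (2 mol %), NaIO4 (4 equiv), 2,6-lutidine, dioxane/H2O, 25 °C
Reagents that add atoms: osmium tetroxide (catalytic oxygen carrier), O=[Os](=O)(=O)=O; sodium periodate, [Na+].[O-]I(=O)(=O)=O
Why: Lemieux–Johnson cleavage; OsO4 should take the electron-rich 1,2-disubstituted alkene and leave the tetrasubstituted acceptor alkene and the arene, and periodate cleaves the diol to the neopentyl aldehyde (C8).

Step 14
Reactants: 22 aldehyde
Product: 23 methyl (4E,8S,9S,10E)-4-acetyl-9-[(2,5-dimethoxy-3-methylphenyl)methyl]-5,8,9-trimethyl-12-oxododeca-4,10-dienoate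
Conditions: Ph3P=CHCHO, PhMe, 90 °C
Reagents that add atoms: (triphenylphosphoranylidene)acetaldehyde, O=CC=P(c1ccccc1)(c1ccccc1)c1ccccc1
Why: Wittig reaction with a stabilised ylide gives the E-enal (C7 plus the activating formyl group); the hindered conjugated ketone does not react.

Step 15
Reactants: 23 enal enone
Product: 24 methyl (4E,8S,9S,10E)-4-{1-[(tert-butyldimethylsilyl)oxy]ethenyl}-9-[(2,5-dimethoxy-3-methylphenyl)methyl]-5,8,9-trimethyl-12-oxododeca-4,10-dienoate
Conditions: TBSOTf, Et3N, CH2Cl2, −78 → 0 °C; non-aqueous work-up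
Reagents that add atoms: tert-butyldimethylsilyl trifluoromethanesulfonate, CC(C)(C)[Si](C)(C)OS(=O)(=O)C(F)(F)F
Why: Soft enolisation of the methyl ketone towards C6 gives the cross-conjugated 2-silyloxydiene; the enal has no enolisable hydrogen (C14 is quaternary) and the ester is not enolised by Et3N.

Step 16
Reactants: 24 silyloxy triene aldehyde
Product: 25 trans-fused cycloadduct (ring B: C5(OTBS)=C10 enol ether with the ester chain on C10, 7α-CHO, 8α-H, 9β-Me; ring C: 13α-Me, 14β-Me, 14α-CH2Ar)
Conditions: PhMe (0.005 M), 2,6-di-tert-butyl-4-methylphenol (trace), base-washed sealed tube, 120 °C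
Reagents that add atoms: none
Why: Thermal, concerted but asynchronous [4+2] cycloaddition (type 1 intramolecular Diels–Alder reaction) of the 2-silyloxydiene C6=C5–C10=C9 with the E-enal C7=C8; the closest precedents are thermal cyclisations of 1,7,9-decatrienals and of 2-silyloxydienes tethered to enals to give trans-decalins. Ring C closes through C8–C9 as the chair-like six-atom tether ring (C9–C11–C12–C13–C14–C8), and ring B closes as the new cyclohexene through C6–C7 and C8–C9 in the boat-like cycloaddition array. The trans fusion (C8–H anti to C9–Me) follows from the E geometry of C9=C10 (tether outside, methyl inside) together with the endo position of the formyl group, which puts the tether exo; C7 is fixed by the E-enal geometry and disappears in step 17. The π-face is chosen by the quaternary C14: in the favoured chair its methyl is axial, syn to the inside C9 methyl, and the 2,6-disubstituted benzyl group is equatorial, whereas the other face would put the benzyl group axial, where every rotamer meets a syn-pentane contact (C9–Me, C13–Me or C7). The step needs endo over exo selectivity (helped by the formyl group and by the C10 chain, which would lie over ring C in the cis-fused mode), this facial selectivity, and a rate at 120 °C that outruns the 1,5-hydrogen shift of the cis-methyl diene; the last point is secured by enal activation and by the 2,3-disubstituted, s-cis-biased diene, although the tether forces the electronically less favoured orientation relative to the silyloxy group. The C5=C10 silyl enol ether that results is the handle used next for C10 and C5.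

Step 17
Reactants: 25 cycloadduct
Product: 27 methyl 3-[(1S,4aR,5S,6S,8aR)-5-[(2,5-dimethoxy-3-methylphenyl)methyl]-5,6,8a-trimethyl-2-oxodecahydronaphthalen-1-yl]propanoate, via decarbonylated silyl enol ether 26 (not isolated)
Conditions: RhCl(PPh3)3 (1.1 equiv), xylene, 130 °C; then HCl (1 M), THF, 25 °C
Reagents that add atoms: none
Why: Tsuji–Wilkinson decarbonylation replaces the formyl group by hydrogen (C7 becomes CH2), and acid hydrolysis of the silyl enol ether protonates C10 axially, anti to the axial C9 methyl, which is also the thermodynamically preferred epimer (equatorial chain) of this enolisable centre.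

Step 18
Reactants: 27 keto ester
Product: 29 δ-lactone (C3 carboxyl bonded to the C5 oxygen; C5 carries a β-axial oxygen and an α-equatorial isopropenyl group), via tertiary alkoxide 28 (not isolated)
Conditions: CeCl3, CH2=C(CH3)MgBr (1.3 equiv), THF, −78 → 25 °C
Reagents that add atoms: isopropenylmagnesium bromide, C=C(C)[Mg]Br
Why: Organocerium 1,2-addition (little enolisation, ketone before ester) from the equatorial direction, the axial face of C5 being blocked by the syn-axial C9 methyl, then lactonisation of the tertiary alkoxide onto the δ-ester; the C5 centre is temporary.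

Step 19
Reactants: 29 δ-lactone
Product: 31 3-[(1S,4aR,5S,6S,8aR)-5-[(2,5-dimethoxy-3-methylphenyl)methyl]-5,6,8a-trimethyl-2-(propan-2-ylidene)decahydronaphthalen-1-yl]propanoic acid, via triethylsilyl ester 30 (not isolated)
Conditions: Et3SiH (3 equiv), BF3·OEt2 (2 equiv), CH2Cl2, −78 → −30 °C; aqueous work-up
Reagents that add atoms: none
Why: Ionic hydrogenation (Kursanov–Parnes type): BF3 ionises the tertiary allylic lactone C–O bond to an allyl cation, whose unhindered CH2 terminus takes hydride from the silane (SN1′); this forms the tetrasubstituted isopropylidene and frees the carboxyl group, while low temperature and excess silane should suppress proton loss at C10.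

Step 20
Reactants: 31 dimethyl ether acid
Product: 33 CNP0286368.1, via quinone 32 (not isolated)
Conditions: (NH4)2Ce(NO3)6 (2.5 equiv), MeCN/H2O, 0 °C; then Na2S2O4, H2O/EtOAc, 25 °C
Reagents that add atoms: water, O
Why: Ceric ammonium nitrate oxidative demethylation of the 1,4-dimethoxyarene to the quinone (the electron-rich arene is oxidised before the tetrasubstituted alkene) and dithionite reduction to the hydroquinone.

**Compound list**

1 | (R)-but-3-yn-2-ol | C[C@@H](O)C#C | starting material
2 | dilithium salt of 1 (lithium alkoxide, lithium acetylide) | C[C@@H]([O-])C#[C-].[Li+].[Li+] | intermediate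
3 | (R)-pent-3-yn-2-ol | C[C@@H](O)C#CC | intermediate
4 | sodium cyclic (Z)-alkenylalanate from 3 (five-membered O–Al–C4=C3–C2 ring, two 2-methoxyethoxy groups on Al) | C[C@H]1O[Al-](OCCOC)(OCCOC)C(C)=C1.[Na+] | intermediate
5 | (2R,3Z)-4-iodopent-3-en-2-ol | C[C@@H](O)/C=C(/C)I | intermediate
6 | (2R,3Z)-4-iodo-2-(prop-2-en-1-yloxy)pent-3-ene | C=CCO[C@H](C)/C=C(/C)I | intermediate
7 | methyl 4-acetyl-5-oxohexanoate | CC(=O)C(CCC(=O)OC)C(C)=O | starting material
8 | methyl (4E)-4-acetyl-5-{[(trifluoromethyl)sulfonyl]oxy}hex-4-enoate (triflate anti to acetyl) | CC(=O)/C(CCC(=O)OC)=C(\C)OS(=O)(=O)C(F)(F)F | intermediate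
9 | 4-methoxy-2-methylphenol | COc1ccc(O)c(C)c1 | starting material
10 | 2-hydroxy-5-methoxy-3-methylbenzaldehyde | COc1cc(C)c(O)c(C=O)c1 | intermediate
11 | 2,5-dimethoxy-3-methylbenzaldehyde | COc1cc(C)c(OC)c(C=O)c1 | intermediate
12 | (2,5-dimethoxy-3-methylphenyl)methanol | COc1cc(C)c(OC)c(CO)c1 | intermediate
13 | 1-(chloromethyl)-2,5-dimethoxy-3-methylbenzene | COc1cc(C)c(OC)c(CCl)c1 | intermediate
14 | (2,5-dimethoxy-3-methylbenzyl)zinc chloride | COc1cc(C)c(OC)c(C[Zn]Cl)c1 | intermediate
15 | 1-[(2Z,4R)-2-methyl-4-(prop-2-en-1-yloxy)pent-2-en-1-yl]-2,5-dimethoxy-3-methylbenzene | C=CCO[C@H](C)/C=C(/C)Cc1cc(OC)cc(C)c1OC | intermediate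
16 | 1-[(2Z,4R)-2-methyl-4-{[(1E)-prop-1-en-1-yl]oxy}pent-2-en-1-yl]-2,5-dimethoxy-3-methylbenzene | C/C=C/O[C@H](C)/C=C(/C)Cc1cc(OC)cc(C)c1OC | intermediate
17 | (2R,3R,4E)-3-[(2,5-dimethoxy-3-methylphenyl)methyl]-2,3-dimethylhex-4-enal | O=C[C@H](C)[C@](C)(Cc1cc(OC)cc(C)c1OC)/C=C/C | intermediate
18 | (3S,4R,5E)-4-[(2,5-dimethoxy-3-methylphenyl)methyl]-3,4-dimethylhepta-1,5-diene | C=C[C@H](C)[C@](C)(Cc1cc(OC)cc(C)c1OC)/C=C/C | intermediate
19 | 9-{(3S,4S,5E)-4-[(2,5-dimethoxy-3-methylphenyl)methyl]-3,4-dimethylhept-5-en-1-yl}-9-borabicyclo[3.3.1]nonane | C(C[C@H](C)[C@](C)(Cc1cc(OC)cc(C)c1OC)/C=C/C)B1C2CCCC1CCC2 | intermediate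
20 | methyl (4E,8S,9S,10E)-4-acetyl-9-[(2,5-dimethoxy-3-methylphenyl)methyl]-5,8,9-trimethyldodeca-4,10-dienoate | CC(=O)/C(CCC(=O)OC)=C(\C)CC[C@H](C)[C@](C)(Cc1cc(OC)cc(C)c1OC)/C=C/C | intermediate
21 | 10,11-diol of 20 (mixture at the two carbinol carbons) | CC(=O)/C(CCC(=O)OC)=C(\C)CC[C@H](C)[C@](C)(Cc1cc(OC)cc(C)c1OC)C(O)C(C)O | intermediate
22 | methyl (4E,8S,9S)-4-acetyl-9-[(2,5-dimethoxy-3-methylphenyl)methyl]-5,8,9-trimethyl-10-oxodec-4-enoate | CC(=O)/C(CCC(=O)OC)=C(\C)CC[C@H](C)[C@](C)(Cc1cc(OC)cc(C)c1OC)C=O | intermediate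
23 | methyl (4E,8S,9S,10E)-4-acetyl-9-[(2,5-dimethoxy-3-methylphenyl)methyl]-5,8,9-trimethyl-12-oxododeca-4,10-dienoate | CC(=O)/C(CCC(=O)OC)=C(\C)CC[C@H](C)[C@](C)(Cc1cc(OC)cc(C)c1OC)/C=C/C=O | intermediate
24 | methyl (4E,8S,9S,10E)-4-{1-[(tert-butyldimethylsilyl)oxy]ethenyl}-9-[(2,5-dimethoxy-3-methylphenyl)methyl]-5,8,9-trimethyl-12-oxododeca-4,10-dienoate | C=C(O[Si](C)(C)C(C)(C)C)/C(CCC(=O)OC)=C(\C)CC[C@H](C)[C@](C)(Cc1cc(OC)cc(C)c1OC)/C=C/C=O | intermediate
25 | trans-fused cycloadduct: C5(OTBS)=C10 silyl enol ether with CH2CH2CO2Me on C10, 7α-CHO, 8α-H, 9β-Me, 13α-Me, 14β-Me, 14α-CH2Ar | CC(C)(C)[Si](C)(C)OC1=C(CCC(=O)OC)[C@]2(C)CC[C@H](C)[C@](C)(Cc3cc(OC)cc(C)c3OC)[C@H]2[C@H](C=O)C1 | intermediate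
26 | 25 without the formyl group (C7 = CH2) | CC(C)(C)[Si](C)(C)OC1=C(CCC(=O)OC)[C@]2(C)CC[C@H](C)[C@](C)(Cc3cc(OC)cc(C)c3OC)[C@H]2CC1 | intermediate
27 | methyl 3-[(1S,4aR,5S,6S,8aR)-5-[(2,5-dimethoxy-3-methylphenyl)methyl]-5,6,8a-trimethyl-2-oxodecahydronaphthalen-1-yl]propanoate | O=C1CC[C@H]2[C@@](C)(CC[C@H](C)[C@]2(C)Cc2cc(OC)cc(C)c2OC)[C@@H]1CCC(=O)OC | intermediate
28 | methyl 3-[(1S,2R,4aR,5S,6S,8aR)-5-[(2,5-dimethoxy-3-methylphenyl)methyl]-2-hydroxy-5,6,8a-trimethyl-2-(prop-1-en-2-yl)decahydronaphthalen-1-yl]propanoate, formed as its alkoxide | C=C(C)[C@@]1(O)CC[C@H]2[C@@](C)(CC[C@H](C)[C@]2(C)Cc2cc(OC)cc(C)c2OC)[C@@H]1CCC(=O)OC | intermediate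
29 | δ-lactone of 28 (six-membered ring O–C5–C10–C1–C2–C3(=O); 5β-O, 5α-isopropenyl) | C=C(C)[C@@]12CC[C@H]3[C@@](C)(CC[C@H](C)[C@]3(C)Cc4cc(OC)cc(C)c4OC)[C@@H]1CCC(=O)O2 | intermediate
30 | triethylsilyl ester of 31 | CC(C)=C1CC[C@H]2[C@@](C)(CC[C@H](C)[C@]2(C)Cc2cc(OC)cc(C)c2OC)[C@@H]1CCC(=O)O[Si](CC)(CC)CC | intermediate
31 | 3-[(1S,4aR,5S,6S,8aR)-5-[(2,5-dimethoxy-3-methylphenyl)methyl]-5,6,8a-trimethyl-2-(propan-2-ylidene)decahydronaphthalen-1-yl]propanoic acid | CC(C)=C1CC[C@H]2[C@@](C)(CC[C@H](C)[C@]2(C)Cc2cc(OC)cc(C)c2OC)[C@@H]1CCC(=O)O | intermediate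
32 | quinone of the target (2-alkyl-6-methyl-1,4-benzoquinone) | CC(C)=C1CC[C@H]2[C@@](C)(CC[C@H](C)[C@]2(C)CC2=CC(=O)C=C(C)C2=O)[C@@H]1CCC(=O)O | intermediate
33 | CNP0286368.1, 3-[(1S,4aR,5S,6S,8aR)-5-[(2,5-dihydroxy-3-methylphenyl)methyl]-5,6,8a-trimethyl-2-(propan-2-ylidene)decahydronaphthalen-1-yl]propanoic acid | CC(C)=C1CC[C@H]2[C@@](C)(CC[C@H](C)[C@]2(C)Cc2cc(O)cc(C)c2O)[C@@H]1CCC(=O)O | target

**Step count and risks**

Total step count: 20. Longest linear sequence: 16 steps (steps 5–20, from 9).

Steps most likely to fail: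

Step 16. The uncatalysed cyclisation may discriminate poorly between the two diene faces or between endo and exo modes at the temperature the forced orientation requires, and the cis-methyl diene may isomerise by 1,5-hydrogen shift before it cyclises. The fallback replaces thermal activation by catalyst control at low temperature. It sets out from 23, which is converted with TIPSOTf and Et3N into the triisopropylsilyl dienol ether F1. F1 is cyclised in CH2Cl2 at −78 → −20 °C with a chiral cationic oxazaborolidinium catalyst, the N-protonated (S)-1-(2-methylphenyl)-3,3-diphenyl-tetrahydropyrrolo[1,2-c][1,3,2]oxazaborole bis(trifluoromethylsulfonyl)amide, or its enantiomer if that one is matched with C14. This is a known catalytic Diels–Alder protocol for enals with 2-silyloxydienes and for trienals; the formyl-bound catalyst enforces the endo mode and shields one face. The resulting triisopropylsilyl cycloadduct F2 is taken through the conditions of step 17 and returns to the route at 27.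

Step 19. The allyl cation may lose a proton instead of taking hydride (dienes, or migration of the double bond towards C10 with loss of that stereocentre), or the tetrasubstituted alkene may be reduced further. The fallback makes the isopropylidene by carbonyl coupling instead of ionisation. It sets out from 27, which undergoes a mixed McMurry coupling with excess acetone (TiCl4, Zn, pyridine, THF, reflux) to give the isopropylidene methyl ester F6; saponification (LiOH, THF/MeOH/H2O) returns to the route at 31.

Step 17. Oxidative addition at the hindered secondary aldehyde may be slow, and β-hydride elimination from the alkylrhodium intermediate may give ring alkenes. The fallback removes the carbon as CO2 by radical decarboxylation. It sets out from 25: HCl (1 M)/THF gives the keto aldehyde F3; Pinnick oxidation (NaClO2, NaH2PO4, 2-methyl-2-butene) gives the keto acid F4; N-hydroxypyridine-2-thione, DCC and DMAP give the thiohydroxamate ester F5; Barton decarboxylation (visible light, t-BuSH, benzene) returns to the route at 27.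

**Further compounds**

F1 | step 16 | triisopropylsilyl dienol ether analogue of 24 | C=C(O[Si](C(C)C)(C(C)C)C(C)C)/C(CCC(=O)OC)=C(\C)CC[C@H](C)[C@](C)(Cc1cc(OC)cc(C)c1OC)/C=C/C=O
F2 | step 16 | triisopropylsilyl analogue of cycloadduct 25 | CC(C)[Si](C(C)C)(C(C)C)OC1=C(CCC(=O)OC)[C@]2(C)CC[C@H](C)[C@](C)(Cc3cc(OC)cc(C)c3OC)[C@H]2[C@H](C=O)C1
F3 | step 17 | keto aldehyde (27 carrying 7α-CHO) | O=C1C[C@@H](C=O)[C@H]2[C@@](C)(CC[C@H](C)[C@]2(C)Cc2cc(OC)cc(C)c2OC)[C@@H]1CCC(=O)OC
F4 | step 17 | keto acid (27 carrying 7α-CO2H) | O=C1C[C@@H](C(=O)O)[C@H]2[C@@](C)(CC[C@H](C)[C@]2(C)Cc2cc(OC)cc(C)c2OC)[C@@H]1CCC(=O)OC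
F5 | step 17 | 2-thioxopyridin-1(2H)-yl ester of F4 | O=C1C[C@@H](C(=O)On3ccccc3=S)[C@H]2[C@@](C)(CC[C@H](C)[C@]2(C)Cc2cc(OC)cc(C)c2OC)[C@@H]1CCC(=O)OC
F6 | step 19 | methyl ester of 31 | CC(C)=C1CC[C@H]2[C@@](C)(CC[C@H](C)[C@]2(C)Cc2cc(OC)cc(C)c2OC)[C@@H]1CCC(=O)OC
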